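Assumption: "Bromoclavulone III" is taken to be bromovulone III, methyl (5E,7Z,12R,14Z)-10-bromo-12-hydroxy-9-oxoprosta-5,7,10,14-tetraenoate. Prostanoid numbering is used throughout: C1 is the ester carbon, C8–C12 the ring, C13–C20 the octenyl chain.

## Retrosynthetic overview
1. The target comes from a final neutral oxidation of the C9 carbinol in 9,12-diol 22, so the labile 7Z bromo-trienone appears only in the last step.
2. The 14Z alkene comes from a Wittig reaction on a C14 aldehyde. That aldehyde traces back to 1,2-addition of a Weinreb acetamide enolate to the C12 ketone of 15, anti to C9-OSi, which sets C12.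
3. C7=C8 comes from aldol/E1cB of C12 ketone 10 with enal 13. The usual geometry (chain anti to the C=O, so syn to C9) becomes 7Z once the carbonyl is moved from C12 to C9.
4. Ketone 10 comes from (S)-4-silyloxycyclopentenone 5 by α-bromination, Luche reduction, a silyl swap and oxidation. This 1,3-carbonyl transposition places Br at C10.
5. Enone 5 comes from lipase desymmetrisation of meso-diacetate 1. The only ring (the cyclopentene) is bought intact, so there is no ring-forming step.

## Route

**Step 1**
- Reactants: 1, cis-cyclopent-4-ene-1,3-diyl diacetate (meso)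
- Product: 2, (1R,4S)-4-hydroxycyclopent-2-en-1-yl acetate
- Conditions: porcine pancreatic lipase (a lipase, serine-hydrolase class), 0.1 M phosphate buffer pH 7, rt, pH-stat (1 M NaOH); recrystallise from Et2O/pentane to >99% ee
- Reagents that add atoms: none
- Why: In this enzymatic desymmetrisation the lipase hydrolyses only the acetate on the (S)-carbinol carbon of the achiral meso diester, which fixes the absolute configuration for the whole route.

**Step 2**
- Reactants: 2
- Product: 3, (1R,4S)-4-(tert-butyldimethylsilyloxy)cyclopent-2-en-1-yl acetate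
- Conditions: TBSCl, imidazole, DMF, 0 °C to rt
- Reagents that add atoms: TBSCl, CC(C)(C)[Si](C)(C)Cl
- Why: This is a standard silylation of the free secondary alcohol (future O12), and neither stereocentre is touched.

**Step 3**
- Reactants: 3
- Product: 4, (1R,4S)-4-(tert-butyldimethylsilyloxy)cyclopent-2-en-1-ol
- Conditions: K2CO3, MeOH, 0 °C to rt
- Reagents that add atoms: none
- Why: Base-catalysed transesterification removes the acetate, and the TBS ether is stable to these conditions.

**Step 4**
- Reactants: 4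
- Product: 5, (4S)-4-(tert-butyldimethylsilyloxy)cyclopent-2-en-1-one
- Conditions: activated MnO2, CH2Cl2, rt
- Reagents that add atoms: none
- Why: This neutral allylic alcohol oxidation leaves the γ-silyloxy stereocentre intact.

**Step 5**
- Reactants: 5
- Product: 6, (4S)-2-bromo-4-(tert-butyldimethylsilyloxy)cyclopent-2-en-1-one
- Conditions: Br2, CH2Cl2, 0 °C; then Et3N, 0 °C to rt
- Reagents that add atoms: bromine, BrBr
- Why: Bromine addition followed by dehydrobromination places Br on the α-carbon only (future C10), at a stage when no other alkene is present.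

**Step 6**
- Reactants: 6
- Product: 7, (1R,4S)-2-bromo-4-(tert-butyldimethylsilyloxy)cyclopent-2-en-1-ol (OH cis to OTBS)
- Conditions: NaBH4, CeCl3·7H2O, MeOH, −78 to −20 °C
- Reagents that add atoms: none
- Why: In this Luche 1,2-reduction hydride arrives anti to the OTBS group and gives the cis alcohol (expected dr >10:1, minor isomer removed by chromatography), creating the C9 relay stereocentre.

**Step 7**
- Reactants: 7
- Product: 8, (1R,4S)-2-bromo-1-(tert-butyldiphenylsilyloxy)-4-(tert-butyldimethylsilyloxy)cyclopent-2-ene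
- Conditions: TBDPSCl, imidazole, cat. DMAP, DMF, rt
- Reagents that add atoms: TBDPSCl, CC(C)(C)[Si](Cl)(c1ccccc1)c1ccccc1
- Why: Silylation puts a bulky, acid-stable group on O9 that later shields one ring face.

**Step 8**
- Reactants: 8
- Product: 9, (1S,4R)-3-bromo-4-(tert-butyldiphenylsilyloxy)cyclopent-2-en-1-ol
- Conditions: CSA (10 mol %), MeOH/CH2Cl2 1:1, 0 °C to rt
- Reagents that add atoms: none
- Why: Acid-catalysed desilylation is selective because the TBS ether is about 100 times more acid-labile than the TBDPS ether.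

**Step 9**
- Reactants: 9
- Product: 10, (4R)-3-bromo-4-(tert-butyldiphenylsilyloxy)cyclopent-2-en-1-one
- Conditions: Dess–Martin periodinane, NaHCO3, CH2Cl2, 0 °C to rt
- Reagents that add atoms: none
- Why: This buffered Dess–Martin oxidation completes the 1,3-carbonyl transposition, leaving the ketone at C12, Br at C10 and the C9 stereocentre unchanged.

**Step 10**
- Reactants: 11, methyl hex-5-enoate; 12, (E)-crotonaldehyde
- Product: 13, methyl (5E)-7-oxohept-5-enoate
- Conditions: Hoveyda–Grubbs II (2 mol %), 12 (5 equiv), CH2Cl2, 40 °C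
- Reagents that add atoms: crotonaldehyde (12), C/C=C/C=O
- Why: Olefin cross-metathesis of a type I terminal alkene with an enal gives the E-enal (>20:1), which sets the 5E alkene.

**Step 11**
- Reactants: 10; 13
- Product: 14, methyl (5E)-7-[(1R,2R)-3-bromo-2-(tert-butyldiphenylsilyloxy)-5-oxocyclopent-3-en-1-yl]-7-hydroxyhept-5-enoate (side chain trans to OTBDPS; C7 epimers, not separated)
- Conditions: LDA (1.05 equiv), THF, −78 °C, 30 min; then 13, −78 °C; AcOH quench at −78 °C
- Reagents that add atoms: 13, O=C/C=C/CCCC(=O)OC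
- Why: Kinetic α′-deprotonation gives the cross-conjugated lithium enolate, which cannot lose silyloxide without forming a cyclopentadienone, and it adds 1,2 to the enal (aldol addition) to give stereocentres that are erased in step 12.

**Step 12**
- Reactants: 14
- Product: 15, methyl (5E,7E)-7-[(2R)-3-bromo-2-(tert-butyldiphenylsilyloxy)-5-oxocyclopent-3-en-1-ylidene]hept-5-enoate (C6 anti to the ketone, syn to C9)
- Conditions: Ms2O, Et3N, CH2Cl2, −20 to 0 °C, then neutral Al2O3 if mesylate persists; dark; minimum contact time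
- Reagents that add atoms: none
- Why: Mesylation and E1cB elimination give the favoured alkylidene with the chain anti to the C=O, as is usual for 4-substituted 5-alkylidenecyclopentenones, while chloride-free Ms2O avoids Br/Cl exchange at the vinylogous acyl bromide.

**Step 13**
- Reactants: 15; 16, N-methoxy-N-methylacetamide
- Product: 17, methyl (5E,7E)-7-[(2R,5R)-3-bromo-2-(tert-butyldiphenylsilyloxy)-5-hydroxy-5-{2-[methoxy(methyl)amino]-2-oxoethyl}cyclopent-3-en-1-ylidene]hept-5-enoate (OH cis to OTBDPS)
- Conditions: 16 + LDA (1.3 equiv), THF, −78 °C; add 15, 20 min; AcOH quench at −78 °C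
- Reagents that add atoms: 16, CC(=O)N(C)OC
- Why: The lithium amide enolate adds 1,2 to the ketone under kinetic control from the face anti to the bulky C9-OTBDPS, which sets C12 as R; the separable minor epimer must be removed because it would lead to the enantiomer of the target.

**Step 14**
- Reactants: 17
- Product: 18, the 12-O-triethylsilyl ether of 17
- Conditions: TESOTf, 2,6-lutidine, CH2Cl2, −78 to −20 °C
- Reagents that add atoms: TESOTf, CC[Si](CC)(CC)OS(=O)(=O)C(F)(F)F
- Why: Buffered silylation of the tertiary bis-allylic alcohol blocks retro-aldol and β-elimination in the next two steps.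

**Step 15**
- Reactants: 18
- Product: 19, methyl (5E,7E)-7-[(2R,5R)-3-bromo-2-(tert-butyldiphenylsilyloxy)-5-(2-oxoethyl)-5-(triethylsilyloxy)cyclopent-3-en-1-ylidene]hept-5-enoate
- Conditions: DIBAL-H (1.2 equiv), THF, −78 °C, 45 min; Rochelle salt work-up; used at once
- Reagents that add atoms: none
- Why: In this Weinreb amide reduction the more Lewis-basic amide reacts via a stable chelate faster than the remote methyl ester, which is sluggish toward DIBAL in THF at −78 °C.

**Step 16**
- Reactants: 19; 20, hexyltriphenylphosphonium bromide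
- Product: 21, methyl (5E,7E)-7-[(2R,5R)-3-bromo-2-(tert-butyldiphenylsilyloxy)-5-[(2Z)-oct-2-en-1-yl]-5-(triethylsilyloxy)cyclopent-3-en-1-ylidene]hept-5-enoate
- Conditions: 20 (1.6 equiv), NaHMDS (1.5 equiv), THF, 0 °C; then 19, −78 to −20 °C
- Reagents that add atoms: 20, CCCCCC[P+](c1ccccc1)(c1ccccc1)c1ccccc1.[Br-]
- Why: A salt-free Wittig reaction of a non-stabilised ylide gives the 14Z alkene (≥95:5), and the ester, vinyl bromide and silyl ethers all tolerate it.

**Step 17**
- Reactants: 21
- Product: 22, methyl (5E,7E,9R,12R,14Z)-10-bromo-9,12-dihydroxyprosta-5,7,10,14-tetraenoate (cis-9,12-diol)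
- Conditions: TBAF/AcOH (1:1, 4 equiv), THF, 0 °C to rt; Et3N-deactivated silica
- Reagents that add atoms: none
- Why: Buffered fluoride removes both silyl groups without saponifying the ester or ionising the bis-allylic alcohols.

**Step 18**
- Reactants: 22
- Product: 23, bromovulone III
- Conditions: Dess–Martin periodinane (1.3 equiv), NaHCO3, CH2Cl2, 0 °C, dark; direct filtration through a short silica plug
- Reagents that add atoms: none
- Why: Dess–Martin oxidation can only touch the secondary C9 alcohol, and the unchanged geometry (C6 syn to C9) is now labelled 7Z because the C9 carbonyl outranks C12.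

## Compound list

| No. | Name | SMILES | Role |
|---|---|---|---|
| 1 | cis-cyclopent-4-ene-1,3-diyl diacetate (meso) | CC(=O)O[C@@H]1C[C@H](OC(C)=O)C=C1 | starting material |
| 2 | (1R,4S)-4-hydroxycyclopent-2-en-1-yl acetate | CC(=O)O[C@@H]1C[C@H](O)C=C1 | intermediate |
| 3 | (1R,4S)-4-(TBSO)cyclopent-2-en-1-yl acetate | CC(=O)O[C@@H]1C[C@H](O[Si](C)(C)C(C)(C)C)C=C1 | intermediate |
| 4 | (1R,4S)-4-(TBSO)cyclopent-2-en-1-ol | O[C@@H]1C[C@H](O[Si](C)(C)C(C)(C)C)C=C1 | intermediate |
| 5 | (4S)-4-(TBSO)cyclopent-2-en-1-one | O=C1C[C@H](O[Si](C)(C)C(C)(C)C)C=C1 | intermediate |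
| 6 | (4S)-2-bromo-4-(TBSO)cyclopent-2-en-1-one | O=C1C[C@H](O[Si](C)(C)C(C)(C)C)C=C1Br | intermediate |
| 7 | (1R,4S)-2-bromo-4-(TBSO)cyclopent-2-en-1-ol | O[C@@H]1C[C@H](O[Si](C)(C)C(C)(C)C)C=C1Br | intermediate |
| 8 | (1R,4S)-2-bromo-1-(TBDPSO)-4-(TBSO)cyclopent-2-ene | CC(C)(C)[Si](c1ccccc1)(c1ccccc1)O[C@@H]1C[C@H](O[Si](C)(C)C(C)(C)C)C=C1Br | intermediate |
| 9 | (1S,4R)-3-bromo-4-(TBDPSO)cyclopent-2-en-1-ol | CC(C)(C)[Si](c1ccccc1)(c1ccccc1)O[C@@H]1C[C@H](O)C=C1Br | intermediate |
| 10 | (4R)-3-bromo-4-(TBDPSO)cyclopent-2-en-1-one | CC(C)(C)[Si](c1ccccc1)(c1ccccc1)O[C@@H]1CC(=O)C=C1Br | intermediate |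
| 11 | methyl hex-5-enoate | C=CCCCC(=O)OC | starting material |
| 12 | (E)-crotonaldehyde | C/C=C/C=O | starting material |
| 13 | methyl (5E)-7-oxohept-5-enoate | O=C/C=C/CCCC(=O)OC | intermediate |
| 14 | aldol adduct (8,9-trans, C7 epimers) | CC(C)(C)[Si](c1ccccc1)(c1ccccc1)O[C@@H]1[C@@H](C(O)/C=C/CCCC(=O)OC)C(=O)C=C1Br | intermediate |
| 15 | (5E,7E,9R)-alkylidene bromo-enone (C12 ketone) | CC(C)(C)[Si](c1ccccc1)(c1ccccc1)O[C@@H]1/C(=C\C=C\CCCC(=O)OC)C(=O)C=C1Br | intermediate |
| 16 | N-methoxy-N-methylacetamide | CC(=O)N(C)OC | starting material |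
| 17 | (9R,12R)-tertiary alcohol Weinreb amide | CC(C)(C)[Si](c1ccccc1)(c1ccccc1)O[C@@H]1/C(=C\C=C\CCCC(=O)OC)[C@@](O)(CC(=O)N(C)OC)C=C1Br | intermediate |
| 18 | 12-O-TES ether of 17 | CC(C)(C)[Si](c1ccccc1)(c1ccccc1)O[C@@H]1/C(=C\C=C\CCCC(=O)OC)[C@@](O[Si](CC)(CC)CC)(CC(=O)N(C)OC)C=C1Br | intermediate |
| 19 | C14 aldehyde | CC(C)(C)[Si](c1ccccc1)(c1ccccc1)O[C@@H]1/C(=C\C=C\CCCC(=O)OC)[C@@](O[Si](CC)(CC)CC)(CC=O)C=C1Br | intermediate |
| 20 | hexyltriphenylphosphonium bromide | CCCCCC[P+](c1ccccc1)(c1ccccc1)c1ccccc1.[Br-] | starting material |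
| 21 | bis-silyl (14Z)-tetraene | CC(C)(C)[Si](c1ccccc1)(c1ccccc1)O[C@@H]1/C(=C\C=C\CCCC(=O)OC)[C@@](O[Si](CC)(CC)CC)(C/C=C\CCCCC)C=C1Br | intermediate |
| 22 | methyl (5E,7E,9R,12R,14Z)-10-bromo-9,12-dihydroxyprosta-5,7,10,14-tetraenoate | O[C@@H]1/C(=C\C=C\CCCC(=O)OC)[C@@](O)(C/C=C\CCCCC)C=C1Br | intermediate |
| 23 | bromovulone III, methyl (5E,7Z,12R,14Z)-10-bromo-12-hydroxy-9-oxoprosta-5,7,10,14-tetraenoate | CCCCC/C=C\C[C@@]1(O)C=C(Br)C(=O)/C1=C\C=C\CCCC(=O)OC | target |

## Totals
- Total steps: 18
- Longest linear sequence: 17 (steps 1–9 and 11–18)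

## Three steps most likely to fail
1. **Step 11, lithium enolate of the β-bromo-γ-silyloxy enone.** The risks are γ-deprotonation, erosion of C9 and decomposition. Fallback: avoid the strong-base enolate. Convert 10 to its 2-silyloxydiene by soft enolisation (TMSOTf/Et3N) and run a Lewis-acid Mukaiyama aldol with 13 or its dimethyl acetal. Eliminating the β-oxygen group then gives the same E-alkylidene 15.
2. **Step 13, 1,2-addition to the polyelectrophilic trienone.** The risks are deprotonation, conjugate addition and modest facial selectivity. Fallback: replace the enolate/DIBAL/Wittig sequence. Add allylmagnesium bromide/CeCl3 (fast, non-basic, 1,2-selective), protect O12 as the TES ether, and build the 14Z alkene by Z-selective cross-metathesis with 1-heptene using a cyclometalated Ru catalyst, which ignores E-internal alkenes.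
3. **Step 15, amide versus methyl ester discrimination by DIBAL.** Fallback: remove the competition. Use (E)-7-(silyloxy)hept-2-enal in step 11 so that C1 is carried as a protected alcohol. After global desilylation, oxidise C1 and C9 together with Dess–Martin periodinane, then apply Pinnick oxidation and TMSCHN2 to install the methyl ester last.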